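The route rests on the bond between the carbinol carbon C3 and the neighbouring oxolane carbon C4 (cembrane numbering; C1 is the ring CH bearing the lactone methylene carbon). The C3 hydroxyl next to the C4 methyl is read as a masked 2-methylene allylic alcohol, so the key step closes the 14-membered carbocycle by nickel/chromium coupling of a C3 aldehyde with a C4 alkenyl triflate. Its precursor is an open-chain ε-lactone keto aldehyde that already carries C1, C12 and a 7,8-epoxide. A mercury-triggered transannular cascade then converts the exocyclic methylene and the epoxide into the oxolane ring, the C4 methyl group and the C8 alcohol.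

Key step: step 15

Remark: (E)-geranylacetone, cyclohex-2-en-1-one and potassium ethenyltrifluoroborate are taken as commercial. Atom labels follow cembrane numbering: C3 = CHOH, C4 = oxolane C–CH3, C7 = oxolane CH, C8 = C(CH3)OH, C11 = ketone, C12 = lactone O–C(CH3), C15/C17 = C=CH2, C16 = lactone C=O, C18 = CH3 on C4.

Step 1
Reactants: 1 geranylacetone
Product: 2 (5E)-6,10-dimethylundeca-1,5,9-trien-2-yl triflate
Conditions: LiN(i-Pr)2, THF, −78 °C; then PhNTf2, −78 → 0 °C
Reagents that add atoms: N-phenylbis(trifluoromethanesulfonimide) O=S(=O)(N(c1ccccc1)S(=O)(=O)C(F)(F)F)C(F)(F)F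
Why: Kinetic deprotonation of the methyl ketone at CH3 and O-sulfonylation of the terminal enolate (enol triflate formation) should give the 1,1-disubstituted alkenyl triflate that later becomes C4/C18.

Step 2
Reactants: 2 trienyl triflate
Product: 4 terminal epoxide (5E)-8-(3,3-dimethyloxiran-2-yl)-6-methylocta-1,5-dien-2-yl triflate, via bromohydrin 3 (not isolated)
Conditions: N-bromosuccinimide, THF/H2O, 0 °C; then DBU, CH2Cl2, rt
Reagents that add atoms: water O
Why: Bromohydrin formation in aqueous THF should prefer the terminal trisubstituted alkene (the enol triflate alkene is electron-poor, the internal alkene is shielded in the coiled chain), and the amidine base closes the bromohydrin to the epoxide (intramolecular Williamson reaction).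

Step 3
Reactants: 4 terminal epoxide
Product: 5 aldehyde (5E)-6-methyl-9-oxonona-1,5-dien-2-yl triflate
Conditions: H5IO6, THF/Et2O, 0 °C
Reagents that add atoms: none
Why: Periodic acid hydrolyses the epoxide and cleaves the glycol (periodate cleavage), which removes the isopropylidene carbon as acetone and leaves C11 as the aldehyde.

Step 4
Reactants: 5 aldehyde, 6 cyclohex-2-en-1-one
Product: 7 (9S)-allylic alcohol (5E,9S)-9-hydroxy-6-methyl-9-(6-oxocyclohex-1-en-1-yl)nona-1,5-dien-2-yl triflate
Conditions: PEt3, 3,3′-bis(3,5-dimethylphenyl)-H8-BINOL (10 mol%, the antipode that gives the 9S carbinol), THF, −10 °C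
Reagents that add atoms: none
Why: Morita–Baylis–Hillman reaction in which the chiral diol, hydrogen-bonded to the phosphonium enolate, selects the aldehyde face and so sets the C11 carbinol, which serves as a relay stereocenter for C12 and is erased in step 14.

Step 5
Reactants: 7 (9S)-allylic alcohol
Product: 9 hydroxy ketone with quaternary C12 (5E,9S)-9-hydroxy-6-methyl-9-[(1R)-1-methyl-2-oxocyclohexyl]nona-1,5-dien-2-yl triflate, via alkoxide enolate 8 (not isolated)
Conditions: LiN(SiMe3)2, THF, −78 °C; LiBH(s-Bu)3, −78 °C; then MeI, DMPU, −78 → −30 °C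
Reagents that add atoms: iodomethane CI
Why: Conjugate hydride addition gives only the C12 enolate, and its lithium chelate with the neighbouring alkoxide should be methylated anti to the C10 chain (Fráter–Seebach-type reductive alkylation), which sets C12 from C11.

Step 6
Reactants: 9 hydroxy ketone
Product: 10 triethylsilyl ether of 9
Conditions: Et3SiOTf, 2,6-lutidine, CH2Cl2, −78 °C
Reagents that add atoms: triethylsilyl trifluoromethanesulfonate CC[Si](CC)(CC)OS(=O)(=O)C(F)(F)F
Why: Silylation with the silyl triflate protects the hindered C11 alcohol against retro-aldol cleavage and against the bases used later.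

Step 7
Reactants: 10 silyl ether
Product: 11 enone (5E,9S)-6-methyl-9-[(1R)-1-methyl-2-oxocyclohex-3-en-1-yl]-9-(triethylsilyloxy)nona-1,5-dien-2-yl triflate
Conditions: LiN(i-Pr)2, THF, −78 °C; then N-tert-butylbenzenesulfinimidoyl chloride, −78 °C
Reagents that add atoms: none
Why: C12 is quaternary, so the lithium enolate can form only toward C15, and the sulfinimidoyl chloride dehydrogenates it to the C15=C1 enone (Mukaiyama dehydrogenation).

Step 8
Reactants: 11 enone, 12 potassium ethenyltrifluoroborate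
Product: 13 ketone with C1 set (5E,9S)-9-[(1R,4S)-4-ethenyl-1-methyl-2-oxocyclohexyl]-6-methyl-9-(triethylsilyloxy)nona-1,5-dien-2-yl triflate
Conditions: [Rh(cod)Cl]2 (3 mol%), (S)-BINAP, Et3N, toluene/H2O, 60 °C
Reagents that add atoms: none
Why: Rhodium-catalysed asymmetric 1,4-addition of the alkenyl boron reagent (Hayashi–Miyaura reaction) should set C1 under control of (S)-BINAP, by analogy with the S-selective additions of aryl and alkenyl boron reagents to cyclohexenones with this ligand.

Step 9
Reactants: 13 ketone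
Product: 14 ε-lactone (5E,9S)-9-[(2R,5S)-5-ethenyl-2-methyl-7-oxooxepan-2-yl]-6-methyl-9-(triethylsilyloxy)nona-1,5-dien-2-yl triflate
Conditions: Me3SiOOSiMe3, Me3SiOTf (cat.), CH2Cl2, −40 °C
Reagents that add atoms: bis(trimethylsilyl) peroxide C[Si](C)(C)OO[Si](C)(C)C
Why: Baeyer–Villiger oxidation with the silyl peroxide and silyl triflate leaves C=C bonds untouched, and the quaternary C12 migrates with retention in preference to the C15 methylene, which installs the tertiary C12–O bond of the seven-membered lactone.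

Step 10
Reactants: 14 ε-lactone
Product: 15 (7S,8S)-epoxy lactone
Conditions: ent-Shi ketone (30 mol%), KHSO5 (as 2KHSO5·KHSO4·K2SO4), K2CO3, Bu4NHSO4, MeCN/CH2(OMe)2/aq. Na2B4O7, 0 °C
Reagents that add atoms: potassium peroxymonosulfate [K+].[O-]S(=O)(=O)OO
Why: Shi epoxidation: the chiral dioxirane should attack only the electron-rich trisubstituted (E)-alkene through the spiro transition state, and the ent-ketone should give the (7S,8S)-epoxide, since the D-fructose-derived ketone gives R,R epoxides from such alkenes.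

Step 11
Reactants: 15 epoxy lactone
Product: 18 α-methylene lactone, via Mannich base 16 (not isolated), via ammonium iodide 17 (not isolated)
Conditions: LiN(i-Pr)2, THF, −78 °C; CH2=NMe2+ I−; then MeI, CH2Cl2; aq. NaHCO3
Reagents that add atoms: Eschenmoser's salt C=[N+](C)C.[I-]
Why: Aminomethylation of the lactone enolate, N-methylation and E1cB loss of trimethylamine give the exocyclic methylene (Eschenmoser methylenation), and no ketone or aldehyde is yet present to compete for the base.

Step 12
Reactants: 18 α-methylene lactone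
Product: 19 C11 alcohol
Conditions: Bu4NF, AcOH, THF, 0 °C
Reagents that add atoms: none
Why: Fluoride buffered with acetic acid should cleave the triethylsilyl ether without opening the epoxide or adding to the acrylate.

Step 13
Reactants: 19 C11 alcohol
Product: 21 diol with primary C3 alcohol, via borane adduct 20 (not isolated)
Conditions: 9-BBN, THF, 0 °C → rt; then H2O2, pH 7 phosphate buffer, 0 °C
Reagents that add atoms: hydrogen peroxide OO
Why: 9-BBN should hydroborate the monosubstituted vinyl group far faster than the electron-poor acrylate and enol triflate alkenes and places boron on the terminal carbon, and buffered oxidation gives the C3 alcohol (hydroboration–oxidation).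

Step 14
Reactants: 21 diol
Product: 22 keto aldehyde (seco compound)
Conditions: Dess–Martin periodinane, NaHCO3, CH2Cl2, 0 °C → rt
Reagents that add atoms: none
Why: Dess–Martin oxidation converts the primary C3 alcohol into the aldehyde and the secondary C11 alcohol into the ketone in one buffered operation that spares the epoxide and erases the relay stereocenter.

Step 15
Reactants: 22 keto aldehyde
Product: 23 macrocyclic allylic alcohol (1R,3S,7S,8S,12R)-7,8-epoxy-3-hydroxy-11-oxocembra-4(18),15(17)-dien-16,12-olide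
Conditions: CrCl2 (10 equiv), NiCl2 (2 mol%), N-[2-(4-isopropyl-4,5-dihydro-1,3-oxazol-2-yl)phenyl]methanesulfonamide (the antipode that gives the 3S carbinol), Et3N, THF/MeCN, rt, 2 mM, slow addition
Reagents that add atoms: none
Why: Zerovalent nickel, formed from NiCl2 by CrCl2, inserts into the C4–OTf bond, the alkenyl group passes to chromium, and the alkenyl chromium species (trivalent chromium) adds to the C3 aldehyde. The closest known reaction is the Nozaki–Hiyama–Kishi macrocyclization of ω-formyl alkenyl halides and triflates. The only ring closed is the 14-membered carbocycle, by 14-exo-trig 1,2-addition of C4 to the C3 carbonyl. The new stereocenter C3 should be set under reagent control by the chiral sulfonamide ligand on chromium. The step needs selectivity for the aldehyde over the C11 ketone, the lactone, the acrylate and the epoxide, which the low basicity and aldehyde preference of alkenyl chromium reagents should secure, and it needs ring closure to beat oligomerization, which high dilution secures.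

Step 16
Reactants: 23 macrocyclic allylic alcohol
Product: 25 target, via organomercurial 24 (not isolated)
Conditions: Hg(OCOCF3)2, MeCN, −20 °C; H2O; then Bu3SnH, THF, 0 °C
Reagents that add atoms: water O
Why: Divalent mercury activates the electron-rich C4=C18 alkene, the epoxide oxygen attacks C4 across the ring (5-exo, Markovnikov), the resulting epoxonium ion is opened at the tertiary C8 with inversion by the C11 carbonyl oxygen or water, and tin hydride replaces mercury by hydrogen (oxymercuration–demercuration merged with an epoxide-opening cascade); C4 is fixed because only the cis-bridged oxolane can span the 14-membered ring, C7 is retained and C8 inverted.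

Compound list
1 | (5E)-6,10-dimethylundeca-5,9-dien-2-one (geranylacetone) | CC(C)=CCC/C(C)=C/CCC(C)=O | starting material
2 | (5E)-6,10-dimethylundeca-1,5,9-trien-2-yl trifluoromethanesulfonate | CC(C)=CCC/C(C)=C/CCC(=C)OS(=O)(=O)C(F)(F)F | intermediate
3 | (5E)-9-bromo-10-hydroxy-6,10-dimethylundeca-1,5-dien-2-yl trifluoromethanesulfonate (racemic bromohydrin) | CC(C)(O)C(Br)CC/C(C)=C/CCC(=C)OS(=O)(=O)C(F)(F)F | intermediate
4 | (5E)-8-(3,3-dimethyloxiran-2-yl)-6-methylocta-1,5-dien-2-yl trifluoromethanesulfonate (racemic) | CC1(C)OC1CC/C(C)=C/CCC(=C)OS(=O)(=O)C(F)(F)F | intermediate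
5 | (5E)-6-methyl-9-oxonona-1,5-dien-2-yl trifluoromethanesulfonate | O=CCC/C(C)=C/CCC(=C)OS(=O)(=O)C(F)(F)F | intermediate
6 | cyclohex-2-en-1-one | O=C1C=CCCC1 | starting material
7 | (5E,9S)-9-hydroxy-6-methyl-9-(6-oxocyclohex-1-en-1-yl)nona-1,5-dien-2-yl trifluoromethanesulfonate | O=C1CCCC=C1[C@@H](O)CC/C(C)=C/CCC(=C)OS(=O)(=O)C(F)(F)F | intermediate
8 | dilithium salt (C11 alkoxide and C12 enolate) formed from 7 by conjugate reduction | [Li+].[Li+].[O-]C1=C(CCCC1)[C@@H]([O-])CC/C(C)=C/CCC(=C)OS(=O)(=O)C(F)(F)F | intermediate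
9 | (5E,9S)-9-hydroxy-6-methyl-9-[(1R)-1-methyl-2-oxocyclohexyl]nona-1,5-dien-2-yl trifluoromethanesulfonate | O=C1CCCC[C@]1(C)[C@@H](O)CC/C(C)=C/CCC(=C)OS(=O)(=O)C(F)(F)F | intermediate
10 | (5E,9S)-6-methyl-9-[(1R)-1-methyl-2-oxocyclohexyl]-9-(triethylsilyloxy)nona-1,5-dien-2-yl trifluoromethanesulfonate | O=C1CCCC[C@]1(C)[C@@H](O[Si](CC)(CC)CC)CC/C(C)=C/CCC(=C)OS(=O)(=O)C(F)(F)F | intermediate
11 | (5E,9S)-6-methyl-9-[(1R)-1-methyl-2-oxocyclohex-3-en-1-yl]-9-(triethylsilyloxy)nona-1,5-dien-2-yl trifluoromethanesulfonate | O=C1C=CCC[C@]1(C)[C@@H](O[Si](CC)(CC)CC)CC/C(C)=C/CCC(=C)OS(=O)(=O)C(F)(F)F | intermediate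
12 | potassium ethenyltrifluoroborate | C=C[B-](F)(F)F.[K+] | starting material
13 | (5E,9S)-9-[(1R,4S)-4-ethenyl-1-methyl-2-oxocyclohexyl]-6-methyl-9-(triethylsilyloxy)nona-1,5-dien-2-yl trifluoromethanesulfonate | O=C1C[C@@H](C=C)CC[C@]1(C)[C@@H](O[Si](CC)(CC)CC)CC/C(C)=C/CCC(=C)OS(=O)(=O)C(F)(F)F | intermediate
14 | (5E,9S)-9-[(2R,5S)-5-ethenyl-2-methyl-7-oxooxepan-2-yl]-6-methyl-9-(triethylsilyloxy)nona-1,5-dien-2-yl trifluoromethanesulfonate | O=C1C[C@@H](C=C)CC[C@@](C)(O1)[C@@H](O[Si](CC)(CC)CC)CC/C(C)=C/CCC(=C)OS(=O)(=O)C(F)(F)F | intermediate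
15 | 4-[(2S,3S)-3-{(3S)-3-[(2R,5S)-5-ethenyl-2-methyl-7-oxooxepan-2-yl]-3-(triethylsilyloxy)propyl}-3-methyloxiran-2-yl]but-1-en-2-yl trifluoromethanesulfonate | O=C1C[C@@H](C=C)CC[C@@](C)(O1)[C@@H](O[Si](CC)(CC)CC)CC[C@]2(C)O[C@H]2CCC(=C)OS(=O)(=O)C(F)(F)F | intermediate
16 | Mannich base: 15 bearing CH2NMe2 on the lactone α-carbon C15 (either C15 epimer) | O=C1C(CN(C)C)[C@@H](C=C)CC[C@@](C)(O1)[C@@H](O[Si](CC)(CC)CC)CC[C@]2(C)O[C@H]2CCC(=C)OS(=O)(=O)C(F)(F)F | intermediate
17 | trimethylammonium iodide derived from 16 | O=C1C(C[N+](C)(C)C)[C@@H](C=C)CC[C@@](C)(O1)[C@@H](O[Si](CC)(CC)CC)CC[C@]2(C)O[C@H]2CCC(=C)OS(=O)(=O)C(F)(F)F.[I-] | intermediate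
18 | 4-[(2S,3S)-3-{(3S)-3-[(2R,5R)-5-ethenyl-2-methyl-6-methylidene-7-oxooxepan-2-yl]-3-(triethylsilyloxy)propyl}-3-methyloxiran-2-yl]but-1-en-2-yl trifluoromethanesulfonate | O=C1C(=C)[C@@H](C=C)CC[C@@](C)(O1)[C@@H](O[Si](CC)(CC)CC)CC[C@]2(C)O[C@H]2CCC(=C)OS(=O)(=O)C(F)(F)F | intermediate
19 | 4-[(2S,3S)-3-{(3S)-3-[(2R,5R)-5-ethenyl-2-methyl-6-methylidene-7-oxooxepan-2-yl]-3-hydroxypropyl}-3-methyloxiran-2-yl]but-1-en-2-yl trifluoromethanesulfonate | O=C1C(=C)[C@@H](C=C)CC[C@@](C)(O1)[C@@H](O)CC[C@]2(C)O[C@H]2CCC(=C)OS(=O)(=O)C(F)(F)F | intermediate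
20 | bis(9-borabicyclo[3.3.1]nonan-9-yl) adduct of 19 (B on C3, O-borinate on C11) | O=C1C(=C)[C@@H](CCB3C4CCCC3CCC4)CC[C@@](C)(O1)[C@@H](OB5C6CCCC5CCC6)CC[C@]2(C)O[C@H]2CCC(=C)OS(=O)(=O)C(F)(F)F | intermediate
21 | 4-[(2S,3S)-3-{(3S)-3-hydroxy-3-[(2R,5R)-5-(2-hydroxyethyl)-2-methyl-6-methylidene-7-oxooxepan-2-yl]propyl}-3-methyloxiran-2-yl]but-1-en-2-yl trifluoromethanesulfonate | O=C1C(=C)[C@@H](CCO)CC[C@@](C)(O1)[C@@H](O)CC[C@]2(C)O[C@H]2CCC(=C)OS(=O)(=O)C(F)(F)F | intermediate
22 | 4-[(2S,3S)-3-methyl-3-{3-[(2R,5R)-2-methyl-6-methylidene-7-oxo-5-(2-oxoethyl)oxepan-2-yl]-3-oxopropyl}oxiran-2-yl]but-1-en-2-yl trifluoromethanesulfonate | O=C1C(=C)[C@@H](CC=O)CC[C@@](C)(O1)C(=O)CC[C@]2(C)O[C@H]2CCC(=C)OS(=O)(=O)C(F)(F)F | intermediate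
23 | (1R,3S,7S,8S,12R)-7,8-epoxy-3-hydroxy-11-oxocembra-4(18),15(17)-dien-16,12-olide | C=C1C(=O)O[C@]2(C)CC[C@@H]1C[C@H](O)C(=C)CC[C@@H]3O[C@@]3(C)CCC2=O | intermediate
24 | 18-(trifluoroacetoxymercurio) derivative of 25 | C=C1C(=O)O[C@]2(C)CC[C@@H]1C[C@H](O)[C@@]1(C[Hg]OC(=O)C(F)(F)F)CC[C@H](O1)[C@](C)(O)CCC2=O | intermediate
25 | (1R,3S,4R,7S,8R,12R)-4,7-epoxy-3,8-dihydroxy-11-oxocembr-15(17)-en-16,12-olide (CNP0266269.2) | C=C1C(=O)O[C@]2(C)CC[C@@H]1C[C@H](O)[C@@]1(C)CC[C@H](O1)[C@](C)(O)CCC2=O | target

Total step count: 16. Longest linear sequence: 16 steps (1 → 25; 6 and 12 enter as purchased reactants).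

Steps most likely to fail

1. Step 15 (key step). What may go wrong: poor facial selectivity in the addition to the C3 aldehyde, opening of the epoxide by chloride on trivalent chromium, or oligomerization. Fallback, from 22 back to 23: the coupling is run without chiral ligand (NiCl2/CrCl2, DMSO, high dilution) and should give 23 mixed with its C3 epimer F1. MnO2 then oxidises the allylic carbinols of the mixture to the cross-conjugated enone F2. Reduction with 2-methyl-CBS-oxazaborolidine and catecholborane at −78 °C, which should reduce the enone carbonyl faster than the hindered C11 ketone, sets C3 under reagent control and returns to 23.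

2. Step 16. What may go wrong: intermolecular hydration of the mercurinium ion before the epoxide oxygen attacks (which would invert C7 instead of C8), trapping of the C11 carbonyl as a ketal, or addition of the tin radical to the acrylate. Fallback, from 23 to 25, in separate known operations: dilute HClO4 in aqueous THF opens the epoxide at the tertiary C8 with inversion to the (3S,7S,8R)-triol F3. N-iodosuccinimide then closes the oxolane by iodoetherification of the C4=C18 alkene with the C7 hydroxyl to give the iodide F4. Bu3SnH with Et3B and air removes iodine and gives 25.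

3. Step 5. What may go wrong: loss of facial selectivity in the enolate methylation, retro-aldol cleavage of the aldolate, or 1,2-reduction of the enone. Fallback, from 5 to 13, with the methyl group installed first: commercial 2-methylcyclohex-2-en-1-one is reduced with LiBH(s-Bu)3 and the enolate is trapped with 5 (reductive aldol) to give the racemic aldol F5 as a diastereomer mixture. Silylation as in step 6 gives its silyl ether F6, and dehydrogenation as in step 7 gives the racemic enone F7. The rhodium/(S)-BINAP addition of step 8 then sets C1 in both enantiomers of F7. Chromatography removes the C12-epimeric diastereomers and leaves 13 together with its C11 epimer F8; both are carried on, because C11 becomes a ketone in step 14. At most half of the material is usable.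

Further compounds
F1 | step 15 | (1R,3R,7S,8S,12R)-7,8-epoxy-3-hydroxy-11-oxocembra-4(18),15(17)-dien-16,12-olide (C3 epimer of 23) | C=C1C(=O)O[C@]2(C)CC[C@@H]1C[C@@H](O)C(=C)CC[C@@H]3O[C@@]3(C)CCC2=O
F2 | step 15 | (1R,7S,8S,12R)-7,8-epoxy-3,11-dioxocembra-4(18),15(17)-dien-16,12-olide | C=C1C(=O)O[C@]2(C)CC[C@@H]1CC(=O)C(=C)CC[C@@H]3O[C@@]3(C)CCC2=O
F3 | step 16 | (1R,3S,7S,8R,12R)-3,7,8-trihydroxy-11-oxocembra-4(18),15(17)-dien-16,12-olide | C=C1C(=O)O[C@]2(C)CC[C@@H]1C[C@H](O)C(=C)CC[C@H](O)[C@](C)(O)CCC2=O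
F4 | step 16 | 18-iodo derivative of 25 | C=C1C(=O)O[C@]2(C)CC[C@@H]1C[C@H](O)[C@@]1(CI)CC[C@H](O1)[C@](C)(O)CCC2=O
F5 | step 5 | (5E)-9-hydroxy-6-methyl-9-(1-methyl-2-oxocyclohexyl)nona-1,5-dien-2-yl trifluoromethanesulfonate (racemic, diastereomer mixture) | O=C1CCCCC1(C)C(O)CC/C(C)=C/CCC(=C)OS(=O)(=O)C(F)(F)F
F6 | step 5 | triethylsilyl ether of F5 | O=C1CCCCC1(C)C(O[Si](CC)(CC)CC)CC/C(C)=C/CCC(=C)OS(=O)(=O)C(F)(F)F
F7 | step 5 | (5E)-6-methyl-9-(1-methyl-2-oxocyclohex-3-en-1-yl)-9-(triethylsilyloxy)nona-1,5-dien-2-yl trifluoromethanesulfonate (racemic) | O=C1C=CCCC1(C)C(O[Si](CC)(CC)CC)CC/C(C)=C/CCC(=C)OS(=O)(=O)C(F)(F)F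
F8 | step 5 | (5E,9R)-9-[(1R,4S)-4-ethenyl-1-methyl-2-oxocyclohexyl]-6-methyl-9-(triethylsilyloxy)nona-1,5-dien-2-yl trifluoromethanesulfonate (C11 epimer of 13) | O=C1C[C@@H](C=C)CC[C@]1(C)[C@H](O[Si](CC)(CC)CC)CC/C(C)=C/CCC(=C)OS(=O)(=O)C(F)(F)F
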